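## Retrosynthetic overview

1. The strategy rests on the two adjacent quaternary carbons of the six-membered ring, C6 (ethyl, dienyl) and C7 (ethyl, carboxyl C8), which with the ring alkene C4=C5 make up a γ,δ-unsaturated acid.
2. Late disconnection: the Cb–Cc bond of the dienyl chain comes from hydrozirconation–Negishi coupling of a C6 but-1-ynyl group with (E)-β-bromostyrene; ketal and silyl ester are removed last.
3. Key disconnection: C6–C7 and the cyclohexene ring come from an Ireland–Claisen rearrangement of the silyl ketene acetal of a trans-fused δ-lactone (ring O on C4, carbonyl C8 on C7) whose C4 carries an (E)-enynyl arm.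
4. The lactone comes from chelation-controlled MeMgBr addition to a C4 ynone and ring closure onto the C8 ester; the arm is finished by hydrozirconation–iodination and Sonogashira coupling.
5. Ring order: the five-membered ring is bought as (S)-4-silyloxycyclopentenone and dressed by two trans conjugate additions; the temporary δ-lactone follows (step 10); the cyclohexene forms last (step 13) as the lactone opens.

Key step: step 13

## Remarks

- Atom labels (used for all intermediates): hexahydroindene positions C1 (ethyl), C2 (ketone), C3 (methyl), C3a, C4 (methyl), C5, C6, C7, C7a; C8 is the carboxyl carbon on C7; the dienyl chain is C6–Ca(H)=Cb(Et)–Cc(H)=Cd(H)–Ph. β is the face carrying H-7a, α the opposite face.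
- Assumption: C6 carries a but-1-ynyl group (Ca≡Cb–Et) through the rearrangement instead of an oxygenated one-carbon handle. A C6 hydroxymethyl would lactonise onto the cis C7 carboxyl, and an aldehyde between two quaternary carbons would be a poor olefination partner. The linear alkyne is also the least demanding outside group in the rearrangement.
- Assumption: C7 forms in step 4 as an epimer mixture. Both epimers converge in step 13, where C7 becomes planar. Compounds 7–10, 12 and 14–20 are drawn as the epimer with C7–H α.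
- Compounds 1, 5, 13 and 23 are taken as commercial.

## Route

Step 1
Reactants: 1 (S)-4-(tert-butyldimethylsilyloxy)cyclopent-2-en-1-one
Product: 3 (2,3-trans-3,4-trans)-4-(tert-butyldimethylsilyloxy)-2-methyl-3-vinylcyclopentan-1-one, via bromomagnesium enolate 2 (not isolated)
Conditions: CH2=CHMgBr (1.3 equiv), CuBr·SMe2 (10 mol %), THF, −78 °C; then MeI (5 equiv), HMPA, −78 → −30 °C
Reagents that add atoms: vinylmagnesium bromide, C=C[Mg]Br; iodomethane, CI
Why: Copper-catalysed 1,4-addition of the vinyl Grignard reagent should occur anti to the C7a silyloxy group (sets C3a, vinyl β), and the regiodefined magnesium enolate is then C-methylated anti to the new vinyl group (sets C3, methyl α) in a three-component conjugate addition–enolate alkylation.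

Step 2
Reactants: 3 (2,3-trans-3,4-trans)-4-(tert-butyldimethylsilyloxy)-2-methyl-3-vinylcyclopentan-1-one
Product: 4 trans-5-methyl-4-vinylcyclopent-2-en-1-one
Conditions: DBU (1.2 equiv), CH2Cl2, 0 °C, 30 min
Reagents that add atoms: none
Why: E1cB β-elimination of the silanol through the C1 enolate should give the C1=C7a enone, the short, cold base treatment being chosen to leave the doubly allylic C3a–H untouched.

Step 3
Reactants: 5 methyl butanoate
Product: 6 (E)-1-methoxy-1-(trimethylsilyloxy)but-1-ene
Conditions: LiN(i-Pr)2, THF, −78 °C; then Me3SiCl, −78 → 23 °C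
Reagents that add atoms: chlorotrimethylsilane, C[Si](C)(C)Cl
Why: Kinetic ester enolisation and O-silylation give the ketene silyl acetal for a Mukaiyama–Michael reaction; its geometry has no consequence because C7 is planarised later.

Step 4
Reactants: 4 trans-5-methyl-4-vinylcyclopent-2-en-1-one; 6 (E)-1-methoxy-1-(trimethylsilyloxy)but-1-ene
Product: 8 methyl 2-(3-methyl-4-oxo-2-vinylcyclopentyl)butanoate (ring all-trans), via trimethylsilyl enol ether 7 (not isolated)
Conditions: 6 (1.5 equiv), Sc(OTf)3 (5 mol %), CH2Cl2, −78 °C; then 1 M HCl, THF, 0 °C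
Reagents that add atoms: none
Why: The Lewis-acid-catalysed Mukaiyama–Michael addition should deliver C7 to C7a anti to the adjacent C3a vinyl group (sets C7a, side chain α, H-7a β) under non-basic conditions that spare the acidic C3a–H, and hydrolysis of enol ether 7 gives the ketone with C7 as an inconsequential epimer mixture.

Step 5
Reactants: 8 methyl 2-(3-methyl-4-oxo-2-vinylcyclopentyl)butanoate (ring all-trans)
Product: 9 methyl 2-(2-ethyl-4-methyl-3-oxo-5-vinylcyclopentyl)butanoate (ring all-trans)
Conditions: LiN(i-Pr)2 (1.05 equiv), THF, −78 °C; then EtI (3 equiv), HMPA, −78 → −20 °C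
Reagents that add atoms: iodoethane, CCI
Why: Kinetic deprotonation at the less substituted α-carbon C1 of the ketone (more acidic than the ester) and enolate alkylation anti to the C7a side chain set C1 (ethyl β), which is also the thermodynamically preferred all-trans arrangement.

Step 6
Reactants: 9 methyl 2-(2-ethyl-4-methyl-3-oxo-5-vinylcyclopentyl)butanoate (ring all-trans)
Product: 10 methyl 2-(6-ethyl-9-methyl-8-vinyl-1,4-dioxaspiro[4.4]nonan-7-yl)butanoate
Conditions: Me3SiOCH2CH2OSiMe3 (2 equiv), Me3SiOTf (5 mol %), CH2Cl2, −78 → −20 °C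
Reagents that add atoms: 1,2-bis(trimethylsilyloxy)ethane, C[Si](C)(C)OCCO[Si](C)(C)C
Why: Silyl-triflate-catalysed ketalisation under aprotic conditions masks the hindered C2 ketone without transesterification, and C1 and C3 already have their most stable configuration.

Step 7
Reactants: 10 methyl 2-(6-ethyl-9-methyl-8-vinyl-1,4-dioxaspiro[4.4]nonan-7-yl)butanoate
Product: 12 methyl 2-(6-ethyl-8-formyl-9-methyl-1,4-dioxaspiro[4.4]nonan-7-yl)butanoate, via ozonide 11 (not isolated)
Conditions: O3, CH2Cl2, −78 °C; then PPh3, −78 → 23 °C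
Reagents that add atoms: ozone, [O-][O+]=O
Why: Ozonolysis with reductive work-up cleaves the only alkene to the C4 aldehyde, and C3a stays in its favoured trans,trans configuration.

Step 8
Reactants: 12 methyl 2-(6-ethyl-8-formyl-9-methyl-1,4-dioxaspiro[4.4]nonan-7-yl)butanoate; 13 but-1-yne
Product: 14 methyl 2-[6-ethyl-8-(1-hydroxypent-2-ynyl)-9-methyl-1,4-dioxaspiro[4.4]nonan-7-yl]butanoate (carbinol epimers)
Conditions: 13 (1.5 equiv), n-BuLi (1.4 equiv), THF, −78 °C; then 12, −78 °C; H2O
Reagents that add atoms: none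
Why: 1,2-Addition of the lithium acetylide to the aldehyde is much faster than attack on the hindered ester at −78 °C, and the new carbinol centre is removed in the next step.

Step 9
Reactants: 14 methyl 2-[6-ethyl-8-(1-hydroxypent-2-ynyl)-9-methyl-1,4-dioxaspiro[4.4]nonan-7-yl]butanoate
Product: 15 methyl 2-[6-ethyl-9-methyl-8-(pent-2-ynoyl)-1,4-dioxaspiro[4.4]nonan-7-yl]butanoate
Conditions: Dess–Martin periodinane (1.3 equiv), CH2Cl2, 0 → 23 °C
Reagents that add atoms: none
Why: Dess–Martin oxidation of the secondary propargylic alcohol gives the ynone under mild conditions that leave ketal and ester intact.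

Step 10
Reactants: 15 methyl 2-[6-ethyl-9-methyl-8-(pent-2-ynoyl)-1,4-dioxaspiro[4.4]nonan-7-yl]butanoate
Product: 17 trans-fused but-1-ynyl δ-lactone (C8 carbonyl; ring O on C4; C4 methyl β; C4 butynyl α; C2 ethylene ketal), via bromomagnesium alkoxide 16 (not isolated)
Conditions: MeMgBr (1.3 equiv), CH2Cl2–Et2O, −78 °C; then THF, 23 → 50 °C
Reagents that add atoms: methylmagnesium bromide, C[Mg]Br
Why: In this chelation-controlled Grignard 1,2-addition Mg should bridge the ketone oxygen and the syn oxygen of the C2 dioxolane, so that methyl is delivered anti to C7a (also the Felkin–Anh sense with the branched C7a as the large group); this sets C4 with methyl β and the butynyl group cis to H-3a, and alkoxide 16 then lactonises onto the C8 methyl ester to close the trans-fused δ-lactone.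

Step 11
Reactants: 17 trans-fused but-1-ynyl δ-lactone
Product: 19 δ-lactone with an (E)-2-iodobut-1-enyl group on C4 (ethyl cis to C4), via alkenylzirconocene chloride 18 (not isolated)
Conditions: Cp2Zr(H)Cl (1.6 equiv), THF, 23 °C; then I2 (1.6 equiv), 0 °C
Reagents that add atoms: iodine, II
Why: syn-Hydrozirconation places zirconium on the alkyne carbon remote from the fully substituted C4 (steric control) and iodinolysis proceeds with retention, so the (E)-iodide with ethyl cis to C4 should result.

Step 12
Reactants: 19 δ-lactone with an (E)-2-iodobut-1-enyl group on C4; 13 but-1-yne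
Product: 20 δ-lactone with an (E)-2-ethylhex-1-en-3-ynyl group on C4 (ethyl cis to C4; rearrangement precursor)
Conditions: 13 (3 equiv), Pd(PPh3)2Cl2 (3 mol %), CuI (6 mol %), i-Pr2NH, THF, 23 °C
Reagents that add atoms: none
Why: Sonogashira coupling of the alkenyl iodide proceeds with retention of alkene geometry at room temperature, where the hindered tertiary allylic lactone should not ionise on palladium.

Step 13
Reactants: 20 δ-lactone with an (E)-2-ethylhex-1-en-3-ynyl group on C4
Product: 22 tert-butyldimethylsilyl ester of the C6-butynyl hexahydroindene acid (C4=C5; C6 butynyl β and ethyl α; C7 carboxyl β and ethyl α; C2 ethylene ketal), via silyl ketene acetal 21 (not isolated)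
Conditions: t-BuMe2SiCl (1.5 equiv), HMPA, THF, −78 °C; KN(SiMe3)2 (1.3 equiv), −78 → 0 °C; then toluene, 110 °C
Reagents that add atoms: tert-butyldimethylsilyl chloride, CC(C)(C)[Si](C)(C)Cl
Why: KN(SiMe3)2 removes the pseudo-axial C7–H and O-silylation gives the cyclic ketene acetal 21, whose geometry is fixed by the ring; on heating the lactone leaves its half-chair for a twist-boat in which the C4 enynyl arm lies over C7, and C6–C7 forms as C4–O breaks in a suprafacial, concerted [3,3] shift (Ireland–Claisen rearrangement). The closest known reaction type is the Ireland–Claisen rearrangement of 6-alkenyl δ-lactone and dioxanone silyl ketene acetals through boat-like transition states. The cyclohexene ring (C4, C5, C6, C7, C7a, C3a) closes by this sigmatropic C6–C7 bond formation at the expense of the lactone ring, with the new C4=C5 alkene inside the ring. C7 is controlled by the C4 configuration, because the arm sits on the lactone face cis to H-3a and C6 can reach only that face of C7, so the carboxyl ends β; C6 is controlled by the C5=C6 geometry, the ethyl cis to C4 taking the inside position of the boat (ethyl α) and the butynyl the outside position (β). The step needs the [3,3] path to win over heterolysis of the tertiary allylic C4–O bond and over fragmentation of the enolate, which the internal silyl quench, the rigid trans-fused template and the slim butynyl group (it eclipses the C7 ethyl in the boat) should secure. The strain that the trans-fused cyclopentane adds to the twist-boat is the main risk.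

Step 14
Reactants: 22 tert-butyldimethylsilyl ester of the C6-butynyl hexahydroindene acid; 23 (E)-(2-bromovinyl)benzene
Product: 26 tert-butyldimethylsilyl ester of the target ethylene ketal, via alkenylzirconocene chloride 24 (not isolated), via alkenylzinc chloride 25 (not isolated)
Conditions: Cp2Zr(H)Cl (1.5 equiv), THF, 40 °C; then ZnCl2 (1.5 equiv), Pd(PPh3)4 (5 mol %), 23 (1.3 equiv), THF, 45 °C
Reagents that add atoms: none
Why: syn-Hydrozirconation puts zirconium on Cb, away from the quaternary C6, and Negishi coupling after transmetalation to zinc joins Cb to the (E)-styryl bromide with retention on both partners to give the (E,E)-diene, while the trisubstituted ring alkene, the ketal and the hindered silyl ester should be inert.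

Step 15
Reactants: 26 tert-butyldimethylsilyl ester of the target ethylene ketal
Product: 27 CNP0134269.1
Conditions: 1 M HCl, THF, 23 °C
Reagents that add atoms: water, O
Why: Acid hydrolysis removes the dioxolane and the silyl ester in one operation, and C1 and C3, the only centres that can epimerise through the enol, already have the thermodynamically favoured configuration trans to their neighbours.

## Compound list

1 | (S)-4-(tert-butyldimethylsilyloxy)cyclopent-2-en-1-one | O=C1C=C[C@@H](O[Si](C)(C)C(C)(C)C)C1 | starting material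
2 | bromomagnesium enolate of trans-3-vinyl-4-(tert-butyldimethylsilyloxy)cyclopentanone | Br[Mg]OC1=C[C@H](C=C)[C@@H](O[Si](C)(C)C(C)(C)C)C1 | intermediate (not isolated)
3 | (2,3-trans-3,4-trans)-4-(tert-butyldimethylsilyloxy)-2-methyl-3-vinylcyclopentan-1-one (C3 methyl α; C3a vinyl β; C7a silyloxy α) | O=C1[C@@H](C)[C@H](C=C)[C@@H](O[Si](C)(C)C(C)(C)C)C1 | intermediate
4 | trans-5-methyl-4-vinylcyclopent-2-en-1-one (C3 methyl α; C3a vinyl β) | O=C1C=C[C@@H](C=C)[C@@H]1C | intermediate
5 | methyl butanoate | CCCC(=O)OC | starting material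
6 | (E)-1-methoxy-1-(trimethylsilyloxy)but-1-ene | CC/C=C(\OC)/O[Si](C)(C)C | intermediate
7 | trimethylsilyl enol ether (C1=C2) of 8 | C[Si](C)(C)OC1=C[C@H]([C@@H](CC)C(=O)OC)[C@@H](C=C)[C@@H]1C | intermediate (not isolated)
8 | methyl 2-(3-methyl-4-oxo-2-vinylcyclopentyl)butanoate, ring all-trans (C7a side chain α; vinyl β; methyl α) | O=C1C[C@H]([C@@H](CC)C(=O)OC)[C@@H](C=C)[C@@H]1C | intermediate
9 | methyl 2-(2-ethyl-4-methyl-3-oxo-5-vinylcyclopentyl)butanoate, ring all-trans (C1 ethyl β) | O=C1[C@@H](CC)[C@H]([C@@H](CC)C(=O)OC)[C@@H](C=C)[C@@H]1C | intermediate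
10 | methyl 2-(6-ethyl-9-methyl-8-vinyl-1,4-dioxaspiro[4.4]nonan-7-yl)butanoate (ethylene ketal of 9) | C12(OCCO1)[C@@H](CC)[C@H]([C@@H](CC)C(=O)OC)[C@@H](C=C)[C@@H]2C | intermediate
11 | ozonide of 10 (1,2,4-trioxolan-3-yl on C3a) | C12(OCCO1)[C@@H](CC)[C@H]([C@@H](CC)C(=O)OC)[C@@H](C3OOCO3)[C@@H]2C | intermediate (not isolated)
12 | methyl 2-(6-ethyl-8-formyl-9-methyl-1,4-dioxaspiro[4.4]nonan-7-yl)butanoate | C12(OCCO1)[C@@H](CC)[C@H]([C@@H](CC)C(=O)OC)[C@@H](C=O)[C@@H]2C | intermediate
13 | but-1-yne | C#CCC | starting material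
14 | methyl 2-[6-ethyl-8-(1-hydroxypent-2-ynyl)-9-methyl-1,4-dioxaspiro[4.4]nonan-7-yl]butanoate (both carbinol epimers) | C12(OCCO1)[C@@H](CC)[C@H]([C@@H](CC)C(=O)OC)[C@@H](C(O)C#CCC)[C@@H]2C | intermediate
15 | methyl 2-[6-ethyl-9-methyl-8-(pent-2-ynoyl)-1,4-dioxaspiro[4.4]nonan-7-yl]butanoate | C12(OCCO1)[C@@H](CC)[C@H]([C@@H](CC)C(=O)OC)[C@@H](C(=O)C#CCC)[C@@H]2C | intermediate
16 | bromomagnesium alkoxide of the C4 tertiary alcohol (2-oxidohex-3-yn-2-yl group on C3a) | C12(OCCO1)[C@@H](CC)[C@H]([C@@H](CC)C(=O)OC)[C@@H]([C@](C)(O[Mg]Br)C#CCC)[C@@H]2C | intermediate (not isolated)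
17 | trans-fused δ-lactone: C8(=O)–O–C4 ring on the ketal-protected cyclopentane; C4 methyl β and but-1-ynyl α; C7 ethyl β; C1 ethyl β; C3 methyl α | O=C1O[C@](C)(C#CCC)[C@@H]2[C@H]([C@H](CC)C3(OCCO3)[C@H]2C)[C@H]1CC | intermediate
18 | alkenylzirconocene chloride of 17 (Cp2ZrCl on C6, trans to C4) | O=C1O[C@](C)(/C=C(\CC)/[Zr](Cl)(C4C=CC=C4)C5C=CC=C5)[C@@H]2[C@H]([C@H](CC)C3(OCCO3)[C@H]2C)[C@H]1CC | intermediate (not isolated)
19 | δ-lactone with an (E)-2-iodobut-1-enyl group on C4 (ethyl cis to C4) | O=C1O[C@](C)(/C=C(\CC)/I)[C@@H]2[C@H]([C@H](CC)C3(OCCO3)[C@H]2C)[C@H]1CC | intermediate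
20 | δ-lactone with an (E)-2-ethylhex-1-en-3-ynyl group on C4 (ethyl cis to C4); rearrangement precursor | O=C1O[C@](C)(/C=C(\CC)/C#CCC)[C@@H]2[C@H]([C@H](CC)C3(OCCO3)[C@H]2C)[C@H]1CC | intermediate
21 | cyclic tert-butyldimethylsilyl ketene acetal of 20 (C7=C8) | CC(C)(C)[Si](C)(C)OC=1O[C@](C)(/C=C(\CC)/C#CCC)[C@@H]2[C@H]([C@H](CC)C3(OCCO3)[C@H]2C)C=1CC | intermediate (not isolated)
22 | tert-butyldimethylsilyl 6-(but-1-ynyl)-1,6,7-triethyl-3,4-dimethyl-hexahydroindene-7-carboxylate, C2 ethylene ketal (C4=C5; C6 butynyl β; C7 carboxyl β; trans ring fusion); rearrangement product | CCC#C[C@@]1(CC)C=C(C)[C@@H]2[C@H]([C@H](CC)C3(OCCO3)[C@H]2C)[C@@]1(CC)C(=O)O[Si](C)(C)C(C)(C)C | intermediate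
23 | (E)-(2-bromovinyl)benzene | Br/C=C/c1ccccc1 | starting material
24 | alkenylzirconocene chloride of 22 (Cp2ZrCl on Cb, trans to C6) | CCC(/[Zr](Cl)(C4C=CC=C4)C5C=CC=C5)=C\[C@@]1(CC)C=C(C)[C@@H]2[C@H]([C@H](CC)C3(OCCO3)[C@H]2C)[C@@]1(CC)C(=O)O[Si](C)(C)C(C)(C)C | intermediate (not isolated)
25 | alkenylzinc chloride (ZnCl on Cb) | CCC(/[Zn]Cl)=C\[C@@]1(CC)C=C(C)[C@@H]2[C@H]([C@H](CC)C3(OCCO3)[C@H]2C)[C@@]1(CC)C(=O)O[Si](C)(C)C(C)(C)C | intermediate (not isolated)
26 | tert-butyldimethylsilyl ester of the target ethylene ketal | CCC(/C=C/c1ccccc1)=C\[C@@]1(CC)C=C(C)[C@@H]2[C@H]([C@H](CC)C3(OCCO3)[C@H]2C)[C@@]1(CC)C(=O)O[Si](C)(C)C(C)(C)C | intermediate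
27 | CNP0134269.1: 1,6,7-triethyl-6-[(1E,3E)-2-ethyl-4-phenylbuta-1,3-dienyl]-3,4-dimethyl-2-oxo-2,3,3a,6,7,7a-hexahydro-1H-indene-7-carboxylic acid (1β-ethyl; 3α-methyl; H-3a α; H-7a β; 6β-dienyl; 7β-carboxyl) | CCC(/C=C/c1ccccc1)=C\[C@@]1(CC)C=C(C)[C@@H]2[C@H]([C@H](CC)C(=O)[C@H]2C)[C@@]1(CC)C(=O)O | target

## Step count

Total step count: 15. Longest linear sequence: 14 steps (1 → 27 through steps 1, 2 and 4–15; step 3 is a one-step side branch).

## Steps most likely to fail

**Step 13 (key step).** The trans-fused five-membered ring may keep the ketene acetal from folding into the twist-boat array. Heating could then cleave the tertiary allylic C4–O bond heterolytically, or return lactone after work-up. The fallback gives up the lactone template, forms C6–C7 in an unconstrained chair and closes the cyclohexene by metathesis; it sets out from 10 and returns at 22. Wacker oxidation of the vinyl group of 10 (PdCl2, CuCl, O2, DMF–H2O) would give methyl ketone F1, Wittig methylenation (Ph3P=CH2) the isopropenyl ester F2, and saponification (LiOH) the acid F3. In parallel, pent-2-yn-1-ol would be taken by trans-hydroalumination–iodination (NaAlH2(OCH2CH2OMe)2, then I2) to (Z)-3-iodopent-2-en-1-ol F4 and by Sonogashira coupling with 13 to (Z)-3-ethylhept-2-en-4-yn-1-ol F5. Esterification of F3 with F5 (DCC, DMAP) gives allyl ester F6. LiN(i-Pr)2 followed by t-BuMe2SiCl and HMPA gives the acyclic ketene acetal F7 with C7a cis to the allyloxy group. This should rearrange through a chair near room temperature to the dienyne silyl ester F8, with the C6–C7 bond and both quaternary carbons in place. The chair pairing of this ketene acetal with the Z-alcohol gives the required relative configuration of C6 and C7. The face of C7 is then controlled only by the neighbouring C7a centre, so the wanted diastereomer would have to be separated. Ring-closing metathesis between the isopropenyl group and the new C6 vinyl group (second-generation Grubbs catalyst, (H2IMes)(PCy3)Cl2Ru=CHPh, toluene, 80 °C) closes the ring with the C4=C5 alkene and gives 22.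

**Step 10.** Facial control in the methyl transfer may be lost or reversed if the chelate between the ketone and ketal oxygens does not form, giving the C4 epimer whose arm lies on the wrong lactone face. The fallback introduces the two carbon groups in the opposite order, so that the same facial preference of the C4 carbonyl leads to the opposite C4 configuration; it sets out from 10 and returns at 17. Wacker oxidation of 10 (PdCl2, CuCl, O2) gives the methyl ketone F9. Addition of the cerium acetylide made from 13 (n-BuLi, then CeCl3) gives the tertiary alcohol F10. Catalytic KOt-Bu in THF closes the lactone to 17.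

**Step 14.** Hydrometalation of the alkyne held between the quaternary C6 and the ethyl group may be incomplete or unselective, and transmetalation and coupling of the congested alkenyl metal may be slow. The fallback moves the diene construction ahead of the rearrangement, where the alkyne is not yet flanked by quaternary carbons; it sets out from 20 and returns at 26. Hydrozirconation of 20 (Cp2Zr(H)Cl) would give alkenylzirconocene chloride F11, ZnCl2 the alkenylzinc chloride F12, and coupling with 23 (Pd(PPh3)4) the trienyl lactone F13. Silylation of its potassium enolate (KN(SiMe3)2, t-BuMe2SiCl) gives silyl ketene acetal F14, whose [3,3] shift in hot toluene delivers 26 directly.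

## Further compounds

F1 | step 13 | methyl 2-(8-acetyl-6-ethyl-9-methyl-1,4-dioxaspiro[4.4]nonan-7-yl)butanoate | C12(OCCO1)[C@@H](CC)[C@H]([C@@H](CC)C(=O)OC)[C@@H](C(C)=O)[C@@H]2C
F2 | step 13 | methyl 2-(6-ethyl-9-methyl-8-isopropenyl-1,4-dioxaspiro[4.4]nonan-7-yl)butanoate | C12(OCCO1)[C@@H](CC)[C@H]([C@@H](CC)C(=O)OC)[C@@H](C(C)=C)[C@@H]2C
F3 | step 13 | 2-(6-ethyl-9-methyl-8-isopropenyl-1,4-dioxaspiro[4.4]nonan-7-yl)butanoic acid | C12(OCCO1)[C@@H](CC)[C@H]([C@@H](CC)C(=O)O)[C@@H](C(C)=C)[C@@H]2C
F4 | step 13 | (Z)-3-iodopent-2-en-1-ol | OC/C=C(\I)CC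
F5 | step 13 | (Z)-3-ethylhept-2-en-4-yn-1-ol | OC/C=C(\C#CCC)CC
F6 | step 13 | (Z)-3-ethylhept-2-en-4-ynyl ester of F3 | C12(OCCO1)[C@@H](CC)[C@H]([C@@H](CC)C(=O)OC/C=C(\C#CCC)CC)[C@@H](C(C)=C)[C@@H]2C
F7 | step 13 | tert-butyldimethylsilyl ketene acetal of F6 (C7a cis to the allyloxy group) | C12(OCCO1)[C@@H](CC)[C@H](/C(CC)=C(\OC/C=C(\C#CCC)CC)O[Si](C)(C)C(C)(C)C)[C@@H](C(C)=C)[C@@H]2C
F8 | step 13 | tert-butyldimethylsilyl ester with the C6–C7 bond formed (C6: ethyl, butynyl, vinyl; C7: ethyl, silyl carboxylate; isopropenyl on C3a) | C12(OCCO1)[C@@H](CC)[C@H]([C@@](CC)(C(=O)O[Si](C)(C)C(C)(C)C)[C@@](CC)(C#CCC)C=C)[C@@H](C(C)=C)[C@@H]2C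
F9 | step 10 | methyl 2-(8-acetyl-6-ethyl-9-methyl-1,4-dioxaspiro[4.4]nonan-7-yl)butanoate (same compound as F1) | C12(OCCO1)[C@@H](CC)[C@H]([C@@H](CC)C(=O)OC)[C@@H](C(C)=O)[C@@H]2C
F10 | step 10 | methyl 2-[6-ethyl-8-(2-hydroxyhex-3-yn-2-yl)-9-methyl-1,4-dioxaspiro[4.4]nonan-7-yl]butanoate | C12(OCCO1)[C@@H](CC)[C@H]([C@@H](CC)C(=O)OC)[C@@H]([C@](C)(O)C#CCC)[C@@H]2C
F11 | step 14 | alkenylzirconocene chloride of lactone 20 (Cp2ZrCl on Cb) | O=C1O[C@](C)(/C=C(\CC)/C=C(\CC)/[Zr](Cl)(C4C=CC=C4)C5C=CC=C5)[C@@H]2[C@H]([C@H](CC)C3(OCCO3)[C@H]2C)[C@H]1CC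
F12 | step 14 | alkenylzinc chloride of lactone 20 (ZnCl on Cb) | O=C1O[C@](C)(/C=C(\CC)/C=C(\CC)/[Zn]Cl)[C@@H]2[C@H]([C@H](CC)C3(OCCO3)[C@H]2C)[C@H]1CC
F13 | step 14 | δ-lactone with the (1E,3E,5E)-2,4-diethyl-6-phenylhexa-1,3,5-trienyl group on C4 | O=C1O[C@](C)(/C=C(\CC)/C=C(\CC)/C=C/c4ccccc4)[C@@H]2[C@H]([C@H](CC)C3(OCCO3)[C@H]2C)[C@H]1CC
F14 | step 14 | cyclic tert-butyldimethylsilyl ketene acetal of F13 | CC(C)(C)[Si](C)(C)OC=1O[C@](C)(/C=C(\CC)/C=C(\CC)/C=C/c4ccccc4)[C@@H]2[C@H]([C@H](CC)C3(OCCO3)[C@H]2C)C=1CC
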